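**Assumption:** the SMILES descriptor is read as (R) at the benzylic carbinol (OH > aryl > CH2 > H) with an E ring olefin; the route is planned for that (R,E) isomer.

## Retrosynthetic overview

1. The (R)-carbinol is set last by asymmetric transfer hydrogenation of the macrocyclic aryl ketone, after acid removal of the MOM groups while C1 is still a ketone.
2. The 22-membered ring (the only ring made; both benzene rings are bought) is closed at the diaryl ether C–O bond by Ir C–H borylation of ring A C5–H, then Cu oxidative etherification with the ring B phenoxide.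
3. The open-chain ketone comes from a ring B aryl Grignard (resorcinol → MOM, ortho-lithiation/oxidation, bromination, silylation) adding to a C14 nitrile.
4. The nitrile comes from two B-alkyl Suzuki couplings: hept-6-enenitrile with (E)-1-iodohepta-1,6-diene (E-olefin from alkyne hydrozirconation), then with MOM-protected 3-bromophenol.

## Route

**Step 1**
Reactants: 1, resorcinol
Product: 2, 1,3-bis(methoxymethoxy)benzene
Conditions: MOMCl (2.5 equiv), i-Pr2NEt, CH2Cl2, 0 °C → rt
Reagents that add atoms: chloromethyl methyl ether, COCCl
Why: Standard O-alkylation of a phenol to the MOM acetal, which later directs ortho-lithiation and cannot migrate to a neighbouring phenol.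

**Step 2**
Reactants: 2, 1,3-bis(methoxymethoxy)benzene
Product: 3, 2,6-bis(methoxymethoxy)phenol
Conditions: n-BuLi, THF, 0 °C; B(OMe)3, −78 °C → rt; H2O2, aq NaOH, 0 °C; NH4Cl work-up
Reagents that add atoms: hydrogen peroxide, OO
Why: Directed ortho-metalation occurs at C2 between the two OMOM groups, and borylation/oxidation of the aryllithium gives the phenol.

**Step 3**
Reactants: 3, 2,6-bis(methoxymethoxy)phenol
Product: 4, 4-bromo-2,6-bis(methoxymethoxy)phenol
Conditions: NBS (1.0 equiv), MeCN, −30 → 0 °C
Reagents that add atoms: N-bromosuccinimide, O=C1CCC(=O)N1Br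
Why: Electrophilic aromatic bromination goes para to the free OH because both ortho positions are blocked.

**Step 4**
Reactants: 4, 4-bromo-2,6-bis(methoxymethoxy)phenol
Product: 5, [4-bromo-2,6-bis(methoxymethoxy)phenoxy](tert-butyl)dimethylsilane
Conditions: TBSCl, imidazole, DMAP (cat.), DMF, 40 °C
Reagents that add atoms: tert-butyldimethylsilyl chloride, CC(C)(C)[Si](C)(C)Cl
Why: Silylation masks the acidic phenol for Grignard formation and leaves a fluoride-labile latent phenoxide for the ring closure.

**Step 5**
Reactants: 6, 3-bromophenol
Product: 7, 1-bromo-3-(methoxymethoxy)benzene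
Conditions: MOMCl, i-Pr2NEt, CH2Cl2, 0 °C → rt
Reagents that add atoms: chloromethyl methyl ether, COCCl
Why: MOM protection of the phenol, stable to the Suzuki, Grignard and borylation steps and removed together with the ring B MOM groups.

**Step 6**
Reactants: 8, 5-bromopent-1-ene
Product: 9, hept-1-en-6-yne
Conditions: lithium acetylide–ethylenediamine, DMSO, 10 °C → rt; distil
Reagents that add atoms: lithium acetylide–ethylenediamine complex, [Li]C#C.NCCN
Why: SN2 alkylation of acetylide by a primary bromide gives the terminal alkyne.

**Step 7**
Reactants: 9, hept-1-en-6-yne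
Product: 10, (E)-1-iodohepta-1,6-diene
Conditions: Cp2Zr(H)Cl (1.05 equiv), CH2Cl2, 0 °C → rt; I2, 0 °C
Reagents that add atoms: iodine, II
Why: Schwartz hydrozirconation adds syn to the terminal alkyne faster than to the terminal alkene, and iodinolysis with retention fixes the E geometry.

**Step 8**
Reactants: 11, hept-6-enenitrile; 10, (E)-1-iodohepta-1,6-diene
Product: 12, (E)-tetradeca-8,13-dienenitrile
Conditions: 11 + 9-BBN (1.0 equiv), THF, 0 °C → rt; then 10 (0.9 equiv), Pd(dppf)Cl2 (3 mol %), AsPh3, Cs2CO3, DMF/H2O, rt
Reagents that add atoms: none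
Why: In this B-alkyl Suzuki–Miyaura coupling 9-BBN hydroborates the terminal alkene anti-Markovnikov without touching the nitrile, and the sp3–sp2 coupling retains the vinyl iodide geometry.

**Step 9**
Reactants: 12, (E)-tetradeca-8,13-dienenitrile; 7, 1-bromo-3-(methoxymethoxy)benzene
Product: 13, (E)-14-[3-(methoxymethoxy)phenyl]tetradec-8-enenitrile
Conditions: 12 + 9-BBN (1.0 equiv), THF, 0 °C → rt; then 7, Pd(dppf)Cl2 (3 mol %), aq K3PO4, THF/DMF, 60 °C
Reagents that add atoms: none
Why: A second B-alkyl Suzuki–Miyaura coupling, in which 9-BBN selects the terminal over the internal E-olefin.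

**Step 10**
Reactants: 5, [4-bromo-2,6-bis(methoxymethoxy)phenoxy](tert-butyl)dimethylsilane; 13, (E)-14-[3-(methoxymethoxy)phenyl]tetradec-8-enenitrile
Product: 14, (E)-1-[4-(tert-butyldimethylsilyloxy)-3,5-bis(methoxymethoxy)phenyl]-14-[3-(methoxymethoxy)phenyl]tetradec-8-en-1-one
Conditions: 5 (1.4 equiv), Mg (I2-activated), THF, 50 °C; then 13, CuBr·SMe2 (5 mol %), THF, 50 °C; 10 % aq citric acid, rt
Reagents that add atoms: water, O (ketone oxygen, from hydrolysis of the ketimine)
Why: Cu(I)-catalysed Grignard addition to the nitrile stops at the N-magnesio ketimine, so mild acid hydrolysis gives the aryl ketone without over-addition and leaves MOM and TBS intact.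

**Step 11**
Reactants: 14, the open-chain TBS/MOM-protected ketone
Product: 15, the tris-MOM macrocyclic ketone: 22-membered diaryl ether in which ring A C5 is bonded to the ring B C4 oxygen, ring A is meta-bridged, ring B is para-bridged, and the olefin is E
Conditions: (i) [Ir(cod)OMe]2 (2.5 mol %), 3,4,7,8-Me4-phenanthroline (5 mol %), B2pin2 (1.2 equiv), THF, 65 °C; evaporate; (ii) syringe-pump over 12 h into Cu(OAc)2 (30 mol %), pyridine (5 equiv), CsF (3 equiv), 4 Å MS, O2 (1 atm), MeCN, 45 °C, final 2 mM
Reagents that add atoms: none (B2pin2 and CsF leave no atoms in the product)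
Why: Proposed new method: a one-pot formal dehydrogenative C–H/O–Si macro-etherification in which the Ir tris-boryl catalyst borylates the only arene C–H of 14 with no ortho substituent (ring A C5; both ring B C–H bonds are flanked by acyl and OMOM), CsF then cleaves the aryl TBS ether to the hindered phenoxide and activates the Bpin as a fluoroborate for transmetalation to Cu(II), and phenoxide ligation, oxidation to Cu(III) and C–O reductive elimination close the strain-free 22-membered ring under high dilution, with O2 turning Cu over; the closest known chemistry is intermolecular sequential Ir-borylation/Chan–Lam etherification of arenes and Chan–Lam macrocyclisation of preformed arylboronic acids.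

**Step 12**
Reactants: 15, tris-MOM macrocyclic ketone
Product: 16, macrocyclic triphenol ketone (the C1 ketone of the target)
Conditions: 3 M aq HCl, MeOH/THF, 50 °C, under Ar
Reagents that add atoms: none
Why: Acid-catalysed acetal hydrolysis removes all three MOM groups while C1 is still a ketone, so no ionisable benzylic alcohol is exposed to acid and the isolated E-olefin and diaryl ether are untouched.

**Step 13**
Reactants: 16, macrocyclic triphenol ketone
Product: 17, target, (R)-carbinol, E-olefin
Conditions: RuCl[(R,R)-TsDPEN](p-cymene) (2 mol %), HCO2H/Et3N (5:2), DMF, 40 °C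
Reagents that add atoms: none
Why: Noyori–Ikariya asymmetric transfer hydrogenation delivers hydride to the Si face of the aryl alkyl ketone (aryl CH/π-controlled six-membered transition state), and (R,R)-TsDPEN gives the (R)-1-arylalkanol while tolerating free phenols and the isolated olefin.

## Compound list

1 | resorcinol | Oc1cccc(O)c1 | starting material
2 | 1,3-bis(methoxymethoxy)benzene | COCOc1cccc(OCOC)c1 | intermediate
3 | 2,6-bis(methoxymethoxy)phenol | COCOc1cccc(OCOC)c1O | intermediate
4 | 4-bromo-2,6-bis(methoxymethoxy)phenol | COCOc1cc(Br)cc(OCOC)c1O | intermediate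
5 | [4-bromo-2,6-bis(methoxymethoxy)phenoxy](tert-butyl)dimethylsilane | COCOc1cc(Br)cc(OCOC)c1O[Si](C)(C)C(C)(C)C | intermediate
6 | 3-bromophenol | Oc1cccc(Br)c1 | starting material
7 | 1-bromo-3-(methoxymethoxy)benzene | COCOc1cccc(Br)c1 | intermediate
8 | 5-bromopent-1-ene | C=CCCCBr | starting material
9 | hept-1-en-6-yne | C=CCCCC#C | intermediate
10 | (E)-1-iodohepta-1,6-diene | I/C=C/CCCC=C | intermediate
11 | hept-6-enenitrile | C=CCCCCC#N | starting material
12 | (E)-tetradeca-8,13-dienenitrile | N#CCCCCCC/C=C/CCCC=C | intermediate
13 | (E)-14-[3-(methoxymethoxy)phenyl]tetradec-8-enenitrile | N#CCCCCCC/C=C/CCCCCc1cccc(OCOC)c1 | intermediate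
14 | (E)-1-[4-(tert-butyldimethylsilyloxy)-3,5-bis(methoxymethoxy)phenyl]-14-[3-(methoxymethoxy)phenyl]tetradec-8-en-1-one | COCOc1cc(cc(OCOC)c1O[Si](C)(C)C(C)(C)C)C(=O)CCCCCC/C=C/CCCCCc1cccc(OCOC)c1 | intermediate
15 | tris-MOM macrocyclic ketone (22-membered diaryl ether, E) | COCOc1cc2cc(c1)Oc1c(OCOC)cc(cc1OCOC)C(=O)CCCCCC/C=C/CCCCC2 | intermediate
16 | macrocyclic triphenol ketone (E) | Oc1cc2cc(c1)Oc1c(O)cc(cc1O)C(=O)CCCCCC/C=C/CCCCC2 | intermediate
17 | target, (R,E) | Oc1cc2cc(c1)Oc1c(O)cc(cc1O)[C@H](O)CCCCCC/C=C/CCCCC2 | target

## Summary

Total step count: 13, with one-pot step 11 counted as one step (14 if its two stages are counted separately).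

Longest linear sequence: 8 (steps 1–4, 10–13; the chain branch 6–9, 10–13 is also 8). If step 11 is counted as two, it is 9 of 14.

Three steps most likely to fail:

- **Step 11 (proposed new C–H borylation/Cu macro-etherification).** Risks are protodeboronation, oligomerisation, and the hindered, para-acyl phenoxide. Fallback with known chemistry: move to a halide-based ring closure. Convert 7 to 1,3-dibromo-5-(methoxymethoxy)benzene (Ir borylation, then CuBr2) and mono-couple it with the 9-BBN adduct of 12. Carry the remaining Br through the step 10 union, remove TBS with TBAF, and close the ring by a classical intramolecular Ullmann etherification (CuI, N,N-dimethylglycine, Cs2CO3, dioxane, 100 °C, 2 mM).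
- **Step 10 (aryl Grignard addition to an enolisable nitrile).** Risks are sluggish addition or α-deprotonation. Fallback: reduce 13 to the aldehyde with DIBAL-H, add the aryllithium from 5 (t-BuLi, −78 °C) to give the racemic benzylic alcohol, and oxidise to 14 with Dess–Martin periodinane.
- **Step 13 (transfer hydrogenation of an electron-rich ketone bearing three free phenols).** Risks are low conversion or eroded ee. Fallback: silylate the three phenols of 16 (TBSCl, imidazole), reduce with (S)-Me-CBS/BH3·SMe2 to the (R)-alcohol, and desilylate with AcOH-buffered TBAF.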